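Read at 30 s, both set-ups ask one thing: how much substrate has a target met by then?

| flask | substrate | remark | time |
|---|---|---|---|
| ochre | 20 mM | a single well-mixed tank run continuously and read at steady state, 30 s in it on average |  |
| blue | 20 mM | everything together in a closed stirred flask, run for 30 s | 30 s |

- the set-up with the highest share of target in all that became target or side product, at the outlet or at the end ("none" if the first two lie within 2 percentage points) (ochre / blue / none)
- share of target in all that became target or side product, at the outlet or at the end, ochre
- share of target in all that became target or side product, at the outlet or at the end, blue

    substrate ⇌ intermediate A (K1 = 0.11, k1 = 1.3 /s)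
    intermediate A ⇌ intermediate B (K2 = 1.7, k2 = 0.067 /s)
    intermediate A ⇌ intermediate C (K3 = 17, k3 = 0.0042 /s)
    intermediate C ⇌ intermediate D (K4 = 3.7, k4 = 0.11 /s)
    intermediate B → target (k5 = 0.15 /s)
    substrate + target → side product (k6 = 2.3 /M/s)
    2 substrate → self-condensation product (k7 = 1.1 /M/s)

Define the exposure as the rate constant 2.3 /M/s times [substrate], summed over the time a target sits. Each side product destroys one target and counts twice. So a surviving fraction s gives a share s/(2−s).

Two chemists dispute this. The first starts with ochre. Substrate and intermediate A relax in 0.0528 s, far shorter than the 30 s, so [intermediate A] is 0.11 times [substrate]. Intermediate C forms with a forward half-life of 170 s, longer than the 30 s, so that branch is dropped. Outflow and the leak to intermediate B remove the pool of substrate plus intermediate A at 0.0444 /s per unit of [substrate], and self-condensation adds its squared term. The balance gives a tank [substrate] of 10.0 mM, half of the charge. A target sits there 30 s on average, so its exposure is 0.692, and a tank survivor fraction of one over one plus that exposure gives 41.9%.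

In blue, the pool starts at 18.0 mM. At that start, self-condensation uses substrate faster than the leak to intermediate B does, and the pool's fractional fall is 0.0357 /s. The selectivity factor, target loss against that fall, is 1.16. A target born at the start of blue collects 0.845, more than the tank's 0.692. So the first chemist picks ochre.

The second chemist objects that target comes through intermediate B, which relaxes in 6.51 s. The second chemist takes a typical target in blue to be born near mid-run. Its exposure, the selectivity factor times the log of the pool's fall over the second half of the reading time, is 0.347. That is half the tank's. I side with this view. With survivors at exp(−exposure), it gives 54.6% for blue, and the best set-up is blue.

The forecast also says blue, with 42% for ochre and 59% for blue, which is above my blue figure. Its ground: "in the flask most target forms late, when substrate has already fallen".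

The simulation gives blue, with 42.2% for ochre and 59.1% for blue. The step to intermediate C makes no difference to blue's share.

The first chemist's ordering returns when blue is read later. At 2.0 min, the same mid-run rule gives an exposure of 0.603, more than the 0.347 of the 30 s reading, and a share of 37.7%. That neighbouring flask reads 37.4%, below ochre's 42.2%. In it, substrate stands at 8.40% of the charge, and side product at 17.4% exceeds target at 10.4%.

The rate constants stand for no real mixture; no experiment stands behind them.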